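Ring B occurs twice and every one of its carbons is substituted: C1 carries the propionyl group, C2, C4 and C6 carry oxygen, C3 the bridge to a terminal ring A, and C5 the central CH2 that both rings B have in common. The route cuts the two outer bridges and then both rings B. A two-directional Danheiser benzannulation joins a CH2-linked bis(3-ethoxycyclobutenone) with two molecules of a ketal-masked propionyl ynol ether. One operation closes both benzene rings (C1–C2 and C5–C6 of each ring B) with all three oxygens differentiated, the acyl group masked and C3 free.

Key step: step 6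

Remarks on the chemistry:
- The target has no stereocentre. The enolised rings A are drawn in the tautomer of the target SMILES.
- In the annulation product the central CH2 lies para to the new hydroxyl and between the two ethoxy groups, so each aryl ring is numbered 2,6-diethoxy-4-hydroxy-3-(dioxolanyl).
- Step 2 consumes two molecules of 4 for each molecule of formaldehyde: both four-membered rings of 7 come from 4, and the bridging CH2 comes from 5.
- The alkyne is used in excess in step 6, and its ketal is brought in through a cyclic orthoester so that the ynol ether never meets protic acid.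
- Assumption: 1-(2,4,6-trihydroxyphenyl)propan-1-one and triethyl orthopropionate are taken as commercially available.

Step 1
Reactants: 1 ethoxyacetylene; 2 acetyl chloride
Product: 4 3-ethoxycyclobut-2-en-1-one, via ketene 3 (not isolated)
Conditions: 2 (2 equiv), Et3N (2 equiv), Et2O, 0 °C to rt, slow addition
Reagents that add atoms: none
Why: Dehydrochlorination of the acid chloride should generate ketene, which adds [2+2] to the ynol ether with its carbonyl carbon bonding to the unsubstituted alkyne carbon (ketene–alkynyl ether cycloaddition).

Step 2
Reactants: 4 3-ethoxycyclobut-2-en-1-one; 5 formaldehyde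
Product: 7 2,2'-methylenebis(3-hydroxycyclobut-2-en-1-one), via cyclobutane-1,3-dione 6 (not isolated)
Conditions: 4 (2.0 equiv), HCl (cat.), H2O/THF, 0 °C to rt; then 37% aq. 5 (1.0 equiv), rt
Reagents that add atoms: water, O
Why: Two molecules of 4 react per molecule of 5: acid hydrolysis of each vinylogous ester should give the strongly acidic dione 6, one molecule of which condenses through its enol carbon C2 with formaldehyde while the second adds to the resulting 2-methylene dione (Knoevenagel condensation then Michael addition, as for other cyclic 1,3-diones), and telescoping avoids storing the labile dione.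

Step 3
Reactants: 7 2,2'-methylenebis(3-hydroxycyclobut-2-en-1-one)
Product: 8 2,2'-methylenebis(3-ethoxycyclobut-2-en-1-one)
Conditions: iPr2NEt (2.2 equiv), Et3O+ BF4− (2.2 equiv), CH2Cl2, −20 to 0 °C
Reagents that add atoms: triethyloxonium tetrafluoroborate, CC[O+](CC)CC.F[B-](F)(F)F
Why: The hard oxonium salt should O-ethylate the ammonium enolate of each vinylogous acid (enol ether formation); C2 is already substituted, both carbonyls of a ring are equivalent, and no nucleophile is present that could open the strained ring.

Step 4
Reactants: 9 triethyl orthopropionate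
Product: 10 2-ethoxy-2-ethyl-1,3-dioxolane
Conditions: HOCH2CH2OH (1.0 equiv), TsOH (cat.), 100 °C, EtOH distilled off
Reagents that add atoms: ethane-1,2-diol, OCCO
Why: Acid-catalysed orthoester exchange should replace two ethoxy groups by the diol, driven by removal of ethanol and by closure of the five-membered ring.

Step 5
Reactants: 1 ethoxyacetylene; 10 2-ethoxy-2-ethyl-1,3-dioxolane
Product: 12 2-(ethoxyethynyl)-2-ethyl-1,3-dioxolane, via ethoxyethynylmagnesium bromide 11 (not isolated)
Conditions: 1 (1.2 equiv), EtMgBr (1.1 equiv), THF, 0 °C to rt; then 10, THF/PhMe, 50–60 °C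
Reagents that add atoms: none
Why: The alkynylmagnesium bromide should displace the exocyclic ethoxy group of the cyclic orthoester through the magnesium-assisted dioxolan-2-ylium ion (Bodroux–Chichibabin ketal synthesis), a basic, acid-free way to the propargylic ketal.

Step 6
Reactants: 8 2,2'-methylenebis(3-ethoxycyclobut-2-en-1-one); 12 2-(ethoxyethynyl)-2-ethyl-1,3-dioxolane
Product: 15 bis[2,6-diethoxy-3-(2-ethyl-1,3-dioxolan-2-yl)-4-hydroxyphenyl]methane, via ethoxy vinylketene 13 (not isolated), via mono-annulated phenol 14 (not isolated)
Conditions: 12 (3 equiv), PhMe, 80–100 °C, sealed tube, argon; then K2CO3, MeOH, rt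
Reagents that add atoms: none
Why: Each four-membered ring of 8 opens by thermal 4π electrocyclic cleavage of its C(=O)–CH2 bond to a 3-ethoxy vinylketene (13 for the first ring); the ketene C=C adds [2+2] to the electron-rich alkyne 12, the carbonyl carbon bonding to the ketal-bearing alkyne carbon and the ketene α-carbon (the one holding the central CH2) to the ethoxy-bearing carbon, and the 4-vinylcyclobutenone so formed reopens to a dienylketene that ring-closes and tautomerises to the phenol (14, then 15). This is the Danheiser benzannulation of a cyclobutenone with an alkynyl ether, run in two directions on one substrate. Each benzene ring is closed by thermal 6π electrocyclisation of the dienylketene (ketene carbon onto the terminal =CH2), so the two new skeletal bonds per ring are C1–C2 and C5–C6 of ring B. No stereocentre is created. The only selectivity needed is regiochemical and is set by the polarisation of the ynol ether, which places the masked propionyl group between the new hydroxyl and an ethoxy group and leaves C3 unsubstituted. The new hydroxyl lies para to the CH2 bridge and cannot reach the second ketene within the molecule, excess 12 outcompetes intermolecular O-acylation, the temperature stays below that at which ethyl ynol ethers lose ethylene, and the carbonate methanolysis returns any aryl ester to the phenol.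

Step 7
Reactants: 15 bis[2,6-diethoxy-3-(2-ethyl-1,3-dioxolan-2-yl)-4-hydroxyphenyl]methane
Product: 16 1,1'-[methylenebis(2,4-diethoxy-6-hydroxy-3,1-phenylene)]di(propan-1-one)
Conditions: 1 M HCl, THF, rt
Reagents that add atoms: water, O
Why: Ketal hydrolysis should be fast because the benzylic oxocarbenium ion is stabilised by the ortho- and para-oxygenated ring, while aryl ethyl ethers and the diarylmethane are inert to dilute acid.

Step 8
Reactants: 16 1,1'-[methylenebis(2,4-diethoxy-6-hydroxy-3,1-phenylene)]di(propan-1-one)
Product: 17 1,1'-[methylenebis(2,4,6-trihydroxy-3,1-phenylene)]di(propan-1-one)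
Conditions: BBr3 (10 equiv), CH2Cl2, −78 °C to rt; then H2O, 0 °C
Reagents that add atoms: none
Why: BBr3 should cleave all four aryl ethyl ethers by O-complexation and bromide attack at the ethyl CH2 (Lewis acid ether cleavage), the ether next to each ketone being helped by chelation, while the ketones and the CH2 bridge persist at low temperature.

Step 9
Reactants: 18 1-(2,4,6-trihydroxyphenyl)propan-1-one
Product: 19 3,5-dihydroxy-6,6-dimethyl-2-propanoylcyclohexa-2,4-dien-1-one
Conditions: NaOMe (2.5 equiv), MeI (2.2 equiv), MeOH, 0 °C to rt; 1 M HCl work-up
Reagents that add atoms: iodomethane, CI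
Why: The phloroglucinol enolate should be C-methylated twice at one ring carbon with loss of aromaticity (geminal C-alkylation, the classical entry to acylfilicinic acids), and limiting MeI to about two equivalents holds the reaction at this stage.

Step 10
Reactants: 19 3,5-dihydroxy-6,6-dimethyl-2-propanoylcyclohexa-2,4-dien-1-one
Product: 20 4-[(dimethylamino)methyl]-3,5-dihydroxy-6,6-dimethyl-2-propanoylcyclohexa-2,4-dien-1-one hydroiodide
Conditions: CH2=NMe2+ I− (1.05 equiv), CH2Cl2, 0 °C to rt
Reagents that add atoms: N,N-dimethylmethyleneiminium iodide, C=[N+](C)C.[I-]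
Why: The enolised triketone should attack the preformed iminium ion at its only unsubstituted ring carbon (Mannich aminomethylation), and the product stays protonated as the ammonium iodide, which holds back premature elimination.

Step 11
Reactants: 17 1,1'-[methylenebis(2,4,6-trihydroxy-3,1-phenylene)]di(propan-1-one); 20 4-[(dimethylamino)methyl]-3,5-dihydroxy-6,6-dimethyl-2-propanoylcyclohexa-2,4-dien-1-one hydroiodide
Product: 23 CNP0541376.0 (target), via methylene trione 21 (not isolated), via mono-coupled trimer 22 (not isolated)
Conditions: 20 (2.4 equiv), NaOAc (0.2 equiv), MeCN/THF, 50 °C, argon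
Reagents that add atoms: none
Why: Warming the Mannich salt should release dimethylammonium iodide and the enone methide 21 (retro-Mannich elimination), which is attacked by the single free carbon C3 of each ring B of 17, flanked by two hydroxyls (Michael addition, a vinylogous Friedel–Crafts alkylation), first to 22 and then to 23; the electrophile has no free ring carbon of its own, and reversible O-adducts funnel to the C-alkylated product.

Compound list
1 | ethoxyacetylene (ethoxyethyne) | C#COCC | starting material
2 | acetyl chloride | CC(Cl)=O | starting material
3 | ketene (ethenone) | C=C=O | intermediate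
4 | 3-ethoxycyclobut-2-en-1-one | CCOC1=CC(=O)C1 | intermediate
5 | formaldehyde | C=O | starting material
6 | cyclobutane-1,3-dione | O=C1CC(=O)C1 | intermediate
7 | 2,2'-methylenebis(3-hydroxycyclobut-2-en-1-one) | O=C1CC(O)=C1CC1=C(O)CC1=O | intermediate
8 | 2,2'-methylenebis(3-ethoxycyclobut-2-en-1-one) | O=C1CC(OCC)=C1CC1=C(OCC)CC1=O | intermediate
9 | triethyl orthopropionate (1,1,1-triethoxypropane) | CCC(OCC)(OCC)OCC | starting material
10 | 2-ethoxy-2-ethyl-1,3-dioxolane | CCOC1(CC)OCCO1 | intermediate
11 | (ethoxyethynyl)magnesium bromide | CCOC#C[Mg]Br | intermediate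
12 | 2-(ethoxyethynyl)-2-ethyl-1,3-dioxolane | CCOC#CC1(CC)OCCO1 | intermediate
13 | 3-ethoxy-2-[(2-ethoxy-4-oxocyclobut-1-en-1-yl)methyl]buta-1,3-dien-1-one | O=C=C(CC1=C(OCC)CC1=O)C(OCC)=C | intermediate
14 | 2-{[2,6-diethoxy-3-(2-ethyl-1,3-dioxolan-2-yl)-4-hydroxyphenyl]methyl}-3-ethoxycyclobut-2-en-1-one | CCC1(OCCO1)c1c(O)cc(OCC)c(CC2=C(OCC)CC2=O)c1OCC | intermediate
15 | bis[2,6-diethoxy-3-(2-ethyl-1,3-dioxolan-2-yl)-4-hydroxyphenyl]methane | CCC1(OCCO1)c1c(O)cc(OCC)c(Cc2c(OCC)cc(O)c(C3(CC)OCCO3)c2OCC)c1OCC | intermediate
16 | 1,1'-[methylenebis(2,4-diethoxy-6-hydroxy-3,1-phenylene)]di(propan-1-one) | CCC(=O)c1c(O)cc(OCC)c(Cc2c(OCC)cc(O)c(C(=O)CC)c2OCC)c1OCC | intermediate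
17 | 1,1'-[methylenebis(2,4,6-trihydroxy-3,1-phenylene)]di(propan-1-one) | CCC(=O)c1c(O)cc(O)c(Cc2c(O)cc(O)c(C(=O)CC)c2O)c1O | intermediate
18 | 1-(2,4,6-trihydroxyphenyl)propan-1-one (flopropione) | CCC(=O)c1c(O)cc(O)cc1O | starting material
19 | 3,5-dihydroxy-6,6-dimethyl-2-propanoylcyclohexa-2,4-dien-1-one (propionylfilicinic acid) | CCC(=O)C1=C(O)C=C(O)C(C)(C)C1=O | intermediate
20 | 4-[(dimethylamino)methyl]-3,5-dihydroxy-6,6-dimethyl-2-propanoylcyclohexa-2,4-dien-1-one hydroiodide | CCC(=O)C1=C(O)C(C[NH+](C)C)=C(O)C(C)(C)C1=O.[I-] | intermediate
21 | 3-hydroxy-6,6-dimethyl-4-methylidene-2-propanoylcyclohex-2-ene-1,5-dione | CCC(=O)C1=C(O)C(=C)C(=O)C(C)(C)C1=O | intermediate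
22 | 3,5-dihydroxy-6,6-dimethyl-2-propanoyl-4-({2,4,6-trihydroxy-5-propanoyl-3-[(2,4,6-trihydroxy-3-propanoylphenyl)methyl]phenyl}methyl)cyclohexa-2,4-dien-1-one | CCC(=O)C1=C(O)C(Cc2c(O)c(Cc3c(O)cc(O)c(C(=O)CC)c3O)c(O)c(C(=O)CC)c2O)=C(O)C(C)(C)C1=O | intermediate
23 | CNP0541376.0: 4,4'-{methylenebis[(2,4,6-trihydroxy-5-propanoyl-3,1-phenylene)methylene]}bis(3,5-dihydroxy-6,6-dimethyl-2-propanoylcyclohexa-2,4-dien-1-one), no stereocentre | CCC(=O)C1=C(O)C(Cc2c(O)c(Cc3c(O)c(CC4=C(O)C(C)(C)C(=O)C(C(=O)CC)=C4O)c(O)c(C(=O)CC)c3O)c(O)c(C(=O)CC)c2O)=C(O)C(C)(C)C1=O | target

Total step count: 11.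
Longest linear sequence: 7 steps (steps 1, 2, 3, 6, 7, 8 and 11).

Steps most likely to fail

Risk 1, step 6. The 3-ethoxycyclobutenone rings may open too slowly below 100 °C, while above it the ynol ether fragments to ethylene and a ketene. Vinylketenes may also be captured by the hydroxyl of half-annulated material, which would build ester-linked oligomers in place of the second ring. The fallback gives up the annulation and reaches the same bis-phloroglucinol by known condensation chemistry. It sets out from 18 and 5 and comes back to the route at 17. Excess 18 (about 4 equiv) would be treated with 5 (1 equiv) in dilute aqueous NaOH at 0 °C to rt, so that hydroxymethylation, loss of water to the quinone methide and capture by a second ring give the methylene-bridged dimer. The two free ring positions of 18 are equivalent, the excess of 18 limits chain growth, and unreacted 18 would be recovered. This fallback makes no compound outside the list (F0).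

Risk 2, step 2. In water the strained dione may hydrate and open by retro-Claisen cleavage, and the transient 2-methylene dione may oligomerise before the second dione adds. The fallback separates the two C–C bond formations and runs them without water. It sets out from 4 and comes back at 7. Compound 4 would be hydrolysed as before and 6 isolated by extraction and crystallisation. One equivalent of 6 would then be aminomethylated with N,N-dimethylmethyleneiminium iodide in MeCN at −20 °C to give 2-[(dimethylamino)methyl]-3-hydroxycyclobut-2-en-1-one hydroiodide F1. Warming F1 with a second equivalent of 6 and a catalytic amount of NaOAc in MeCN should release the methylene dione slowly in the presence of a full equivalent of its Michael donor and give 7.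

Risk 3, step 11. The second alkylation may lag behind the first so that mono-coupled material accumulates, and retro-Michael cleavage with re-addition may exchange CH2 bridges and scramble the ring sequence. The fallback reverses the roles of the partners. It sets out from 17 and comes back at 23. Double aminomethylation of 17 at the two C3 positions with N,N-dimethylmethyleneiminium iodide (2.1 equiv, MeCN, 0 °C) would give 1,1'-{methylenebis[5-[(dimethylamino)methyl]-2,4,6-trihydroxy-3,1-phenylene]}di(propan-1-one) dihydroiodide F2. Heating F2 with excess 19 (about 4 equiv, recoverable) and catalytic NaOAc in MeCN should generate an ortho-quinone methide on each ring B, which the enol carbon of 19 captures to give 23. With every C3 already carrying its CH2, no aromatic carbon is left to compete with 19 for the quinone methide.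

Further compounds
F0 | step 6 | none | none
F1 | step 2 | 2-[(dimethylamino)methyl]-3-hydroxycyclobut-2-en-1-one hydroiodide | C[NH+](C)CC1=C(O)CC1=O.[I-]
F2 | step 11 | 1,1'-{methylenebis[5-[(dimethylamino)methyl]-2,4,6-trihydroxy-3,1-phenylene]}di(propan-1-one) dihydroiodide | CCC(=O)c1c(O)c(C[NH+](C)C)c(O)c(Cc2c(O)c(C[NH+](C)C)c(O)c(C(=O)CC)c2O)c1O.[I-].[I-]
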